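If I keep the books on the starting material, the limiting reagent here, with the partner at 1.20 equiv and the second reagent at 1.00 equiv to 4.00 equiv in the asked flasks, then each fraction of the charge stands in one of three entries: left, target or open.

| setting | autumn | dawn | Sunday's | Tuesday's | Saturday's | Friday's |
|---|---|---|---|---|---|---|
| starting material | 0.077 M | 0.077 M | 0.077 M | 0.077 M | 0.077 M | 0.077 M |
| partner | 1.2 equiv | 1.2 equiv | 1.20 equiv | 1.20 equiv | 1.20 equiv | 1.20 equiv |
| second reagent | 0.84 equiv | 3.3 equiv | 4.00 equiv | 4.00 equiv | 1.00 equiv | 1.00 equiv |
| third reagent | 3 equiv | 3 equiv | 3.00 equiv | 3.00 equiv | 3.00 equiv | 3.00 equiv |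
| temperature | −5 °C | 15 °C | 0 °C | 30 °C | 30 °C | 0 °C |
| remark | run made earlier | run made earlier |  |  |  |  |
| time |  |  | 30 h | 30 h | 30 h | 30 h |

| run | time / h | target / % | starting material / % |
|---|---|---|---|
| autumn | 4.00 | 0 | 70 |
| autumn | 10.0 | 0 | 49 |
| autumn | 20.0 | 0 | 34 |
| autumn | 30.0 | 0 | 26 |
| dawn | 1.33 | 0 | 31 |
| dawn | 3.00 | 2 | 13 |
| dawn | 6.00 | 13 | 4 |
| dawn | 15.0 | 30 | 0 |

(standard deviation of a reading: 2 percentage points)



- ranking by amount of target, in percent of the starting material charged, from high to low, at 30 h (Sunday's / Tuesday's / Saturday's / Friday's)
- the amount of target, in percent of the starting material charged of the flask you put first, at 30 h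
- the amount of target, in percent of the starting material charged of the flask you put last, at 30 h

At 15.0 h the dawn run shows 0 % starting material left and 30 % target, so 70.0 % of the charge is my open share, the fraction that has left the starting material and does not stand as target. The autumn run, at 30.0 h, has 26 % left and 0 % target, so its open share is 74.0 %. The target entry equals one minus the other two, so I follow what stays open, not what is made. Dawn's open share stood at 83.0 % at 6.00 h, so it kept a fraction 0.843 of itself up to its last reading, and each of these figures carries the scatter of the readings behind it.

The forecast ranks Tuesday's > Sunday's > Saturday's > Friday's, with 65 % at the top and 0 % at the bottom, on these grounds: “Tuesday is fastest, about 65%, though dawn's slowing hints at a plateau or loss.” In my books that top means an open share of at most 35.0 %, half of dawn's last figure. Tuesday's is warmer than dawn, at 30 °C against 15 °C, and runs for 30 h, which points to a smaller open share than dawn's last figure, but the readings do not say how much of that share is on its way to target, so I give no number of my own and leave the forecast's figure neither confirmed nor refuted.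

The flasks rank Saturday's > Tuesday's > Sunday's > Friday's, from 50.6 % down to 5.56 %.

    2 partner → self-condensation product (k = 0.380 /M/h, Ea = 53.0 kJ/mol)
    starting material + partner → intermediate A (k = 1.60 /M/h, Ea = 61.0 kJ/mol)
    starting material + second reagent → side product (k = 0.300 /M/h, Ea = 71.0 kJ/mol)
    third reagent + intermediate B → target (k = 0.280 /M/h, Ea = 60.0 kJ/mol)
    second reagent + intermediate A → intermediate B (k = 0.120 /M/h, Ea = 61.0 kJ/mol)
    (constants at 0 °C)

Tuesday's ends at 43.2 % target, and its open share of 56.8 % is side product, 56.8 %. Saturday's has 0 % left and 50.6 % target, an open share of 49.4 %, and dawn's 70.0 % was larger. The neighbour, Saturday's recipe at 0.031 M starting material, has 0.089 % left and 34.3 % target at 30 h, so its open share is 65.6 %, more than Saturday's, with side product at 29.9 % and intermediate A at 33.6 %.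

The data are simulated for an exercise; scatter was added.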